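## Retrosynthetic overview

1. The oxirane is the only ring and is formed last: a chiral dioxirane transfers oxygen to the C4=C5 bond of the unprotected (2E,4Z)-dienedioic acid 23, mirroring the presumed biosynthetic oxygenation of the finished seco-acid.
2. 23 comes from an Evans syn-aldol (C12–C13, sets 12S and 13R) of aldehyde 12 with a 3-silyloxypropanoyl oxazolidinone, followed by one-pot removal of auxiliary, methyl ester and silyl group.
3. 12 comes from a one-pot Normant carbocupration of propyne and conjugate addition to methyl but-2-ynoate (C5–C6 and C3–C4, sets 4Z and 2E).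
4. Bromide 5 comes from a copper-catalysed coupling (C8–C9) of the triflate of (R)-3-bromo-2-methylpropan-1-ol (source of C7) with a four-carbon acetal Grignard reagent.

Assumption: the SMILES is read literally as (2E,4S,5R,7R,12S,13R) (C1 = enoic carboxyl, C14 = the other carboxyl), so C3 and C6 are cis on the oxirane (it must come from a 4Z olefin) and the 12-OH/13-CH2OH pair is syn; 1, 3, 6, 7, 13, 14 and the L-series Shi ketone are taken as catalogue chemicals.

## Route

Step 1
Reactants: 1 (2R)-3-bromo-2-methylpropan-1-ol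
Product: 2 (2R)-3-bromo-2-methylpropyl trifluoromethanesulfonate
Conditions: Tf2O, pyridine, CH2Cl2, −78 → −20 °C; cold aqueous wash, used at once
Reagents that add atoms: trifluoromethanesulfonic anhydride (Tf2O), O=S(=O)(OS(=O)(=O)C(F)(F)F)C(F)(F)F
Why: O-sulfonylation of a primary alcohol at low temperature, which leaves the C–O bond and the stereocentre (later C7, R) untouched.

Step 2
Reactants: 2 (2R)-3-bromo-2-methylpropyl trifluoromethanesulfonate; 3 4-chloro-1,1-dimethoxybutane
Product: 5 (2R)-1-bromo-7,7-dimethoxy-2-methylheptane, via alkylmagnesium chloride 4 (not isolated)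
Conditions: 3, Mg, THF, 50 °C; then 2, CuBr·SMe2 (5 mol%), Et2O/THF, −78 → −30 °C
Reagents that add atoms: none
Why: copper-catalysed sp3–sp3 Grignard cross-coupling (Kochi–Schlosser type), in which the primary triflate is displaced orders of magnitude faster than the primary bromide at low temperature; the stereocentre is a spectator.

Step 3
Reactants: 5 (2R)-1-bromo-7,7-dimethoxy-2-methylheptane; 6 propyne; 7 methyl but-2-ynoate
Product: 12 methyl (2E,4Z,7R)-3,5,7-trimethyl-12-oxododeca-2,4-dienoate, via alkylmagnesium bromide 8 (not isolated), via alkenylcopper 9 (not isolated), via cuprio dienoate 10 (not isolated), via dienoate acetal 11 (not isolated)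
Conditions: 5, Mg, Et2O, 35 °C; CuBr·SMe2 (1.0 equiv), Me2S, −45 °C; 6, −25 °C, 3 h; 7, THF, −78 °C, 2 h; HCl/Et2O, −78 °C; then 1 M HCl, THF, 23 °C, 1 h
Reagents that add atoms: water, O
Why: Normant syn-carbocupration of propyne puts the alkyl group on the internal carbon cis to copper (sets 4Z), the alkenylcopper then adds syn across the ynoate (conjugate carbocupration) and protonation with retention gives 2E, and the dilute acid unmasks the dimethyl acetal; C7 is untouched.

Step 4
Reactants: 13 (4R)-4-benzyl-1,3-oxazolidin-2-one; 14 3-[(tert-butyldimethylsilyl)oxy]propanoic acid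
Product: 16 (4R)-4-benzyl-3-{3-[(tert-butyldimethylsilyl)oxy]propanoyl}-1,3-oxazolidin-2-one, via mixed pivalic anhydride 15 (not isolated)
Conditions: 14, PivCl, Et3N, THF, −20 °C; then 13, LiCl, −20 → 23 °C
Reagents that add atoms: none
Why: N-acylation of the oxazolidinone through the mixed pivalic anhydride (LiCl/Et3N protocol), where the hindered pivaloyl carbonyl is not attacked; no stereocentre is formed.

Step 5
Reactants: 16 (4R)-4-benzyl-3-{3-[(tert-butyldimethylsilyl)oxy]propanoyl}-1,3-oxazolidin-2-one; 12 methyl (2E,4Z,7R)-3,5,7-trimethyl-12-oxododeca-2,4-dienoate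
Product: 19 methyl (2E,4Z,7R,12S,13R)-14-[(4R)-4-benzyl-2-oxo-1,3-oxazolidin-3-yl]-13-{[(tert-butyldimethylsilyl)oxy]methyl}-12-hydroxy-3,5,7-trimethyl-14-oxotetradeca-2,4-dienoate, via boron enolate 17 (not isolated), via boron aldolate 18 (not isolated)
Conditions: 16, Bu2BOTf, iPr2NEt, CH2Cl2, −78 → 0 °C; 12, −78 → 0 °C; then pH 7 buffer, MeOH, 30% H2O2, 0 °C
Reagents that add atoms: none
Why: Evans syn-aldol reaction, in which the Z boron enolate reacts through a closed Zimmerman–Traxler chair on the face opposite the benzyl group of the (R)-auxiliary and so sets 12S and 13R (syn) together; the remote ester, diene and C7 do not take part.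

Step 6
Reactants: 19 methyl (2E,4Z,7R,12S,13R)-14-[(4R)-4-benzyl-2-oxo-1,3-oxazolidin-3-yl]-13-{[(tert-butyldimethylsilyl)oxy]methyl}-12-hydroxy-3,5,7-trimethyl-14-oxotetradeca-2,4-dienoate
Product: 23 (2E,4Z,7R,12S,13R)-12-hydroxy-13-(hydroxymethyl)-3,5,7-trimethyltetradeca-2,4-dienedioic acid, via peroxy acid 20 (not isolated), via monoacid 21 (not isolated), via silyl ether diacid 22 (not isolated)
Conditions: LiOH, H2O2, THF/H2O, 0 °C; Na2SO3; CH2Cl2 wash (removes 13); LiOH, THF/MeOH/H2O, 35 °C; then 1 M HCl to pH 1, 23 °C, 2 h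
Reagents that add atoms: hydrogen peroxide, OO; lithium hydroxide, [Li+].[OH-]
Why: Evans hydroperoxide cleavage of the imide at the exocyclic carbonyl (peracid reduced by sulfite), saponification of the methyl dienoate and acid-catalysed hydrolysis of the primary silyl ether, with the carboxylate form protecting C13 against epimerisation and retro-aldol so that C12, C13 and the 4Z geometry are kept.

Step 7
Reactants: 23 (2E,4Z,7R,12S,13R)-12-hydroxy-13-(hydroxymethyl)-3,5,7-trimethyltetradeca-2,4-dienedioic acid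
Product: 24 (2E,4S,5R,7R,12S,13R)-4,5-epoxy-12-hydroxy-13-(hydroxymethyl)-3,5,7-trimethyltetradec-2-enedioic acid
Conditions: L-fructose-derived Shi ketone (ent-Shi ketone, 30 mol%), Oxone (2KHSO5·KHSO4·K2SO4), K2CO3, Bu4NHSO4, Na2B4O7/Na2EDTA buffer, MeCN/DMM/H2O, 0 °C; NaH2PO4 to pH 4
Reagents that add atoms: Oxone (active part KHSO5), [K+].[O-]S(=O)(=O)OO
Why: Shi asymmetric epoxidation, in which the electrophilic chiral dioxirane oxidises only the electron-rich, twisted C4=C5 bond (C2=C3 is deactivated by the carboxyl group) and, with the single olefinic hydrogen H4 in the hindered quadrant of the spiro transition state of the L-series ketone, delivers oxygen to the face that gives 4S,5R, while concerted syn transfer to the 4Z olefin places C3 and C6 cis on the oxirane.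

## Compound list

1 | (2R)-3-bromo-2-methylpropan-1-ol | BrC[C@H](C)CO | starting material
2 | (2R)-3-bromo-2-methylpropyl trifluoromethanesulfonate | BrC[C@H](C)COS(=O)(=O)C(F)(F)F | intermediate
3 | 4-chloro-1,1-dimethoxybutane | COC(OC)CCCCl | starting material
4 | alkylmagnesium chloride: (4,4-dimethoxybutyl)magnesium chloride (not isolated) | COC(OC)CCC[Mg]Cl | intermediate
5 | (2R)-1-bromo-7,7-dimethoxy-2-methylheptane | BrC[C@H](C)CCCCC(OC)OC | intermediate
6 | propyne | CC#C | starting material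
7 | methyl but-2-ynoate | CC#CC(=O)OC | starting material
8 | alkylmagnesium bromide: [(2R)-7,7-dimethoxy-2-methylheptyl]magnesium bromide (not isolated) | Br[Mg]C[C@H](C)CCCCC(OC)OC | intermediate
9 | alkenylcopper: [(1Z,4R)-9,9-dimethoxy-2,4-dimethylnon-1-en-1-yl]copper, alkyl chain cis to Cu (not isolated) | [Cu]/C=C(/C)C[C@H](C)CCCCC(OC)OC | intermediate
10 | cuprio dienoate: methyl (2Z,4Z,7R)-2-cuprio-12,12-dimethoxy-3,5,7-trimethyldodeca-2,4-dienoate, Cu cis to C4 (not isolated) | COC(=O)/C([Cu])=C(\C)/C=C(/C)C[C@H](C)CCCCC(OC)OC | intermediate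
11 | dienoate acetal: methyl (2E,4Z,7R)-12,12-dimethoxy-3,5,7-trimethyldodeca-2,4-dienoate (not isolated) | COC(=O)/C=C(\C)/C=C(/C)C[C@H](C)CCCCC(OC)OC | intermediate
12 | methyl (2E,4Z,7R)-3,5,7-trimethyl-12-oxododeca-2,4-dienoate | COC(=O)/C=C(\C)/C=C(/C)C[C@H](C)CCCCC=O | intermediate
13 | (4R)-4-benzyl-1,3-oxazolidin-2-one | O=C1N[C@H](Cc2ccccc2)CO1 | starting material
14 | 3-[(tert-butyldimethylsilyl)oxy]propanoic acid | CC(C)(C)[Si](C)(C)OCCC(=O)O | starting material
15 | mixed pivalic anhydride: 3-[(tert-butyldimethylsilyl)oxy]propanoic 2,2-dimethylpropanoic anhydride (not isolated) | CC(C)(C)[Si](C)(C)OCCC(=O)OC(=O)C(C)(C)C | intermediate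
16 | (4R)-4-benzyl-3-{3-[(tert-butyldimethylsilyl)oxy]propanoyl}-1,3-oxazolidin-2-one | CC(C)(C)[Si](C)(C)OCCC(=O)N1[C@H](Cc2ccccc2)COC1=O | intermediate
17 | boron enolate: dibutylboron (Z)-enolate of 16 (not isolated) | CCCCB(CCCC)O/C(=C\CO[Si](C)(C)C(C)(C)C)N1[C@H](Cc2ccccc2)COC1=O | intermediate
18 | boron aldolate: 12-O-dibutylboryl derivative of 19 (not isolated) | COC(=O)/C=C(\C)/C=C(/C)C[C@H](C)CCCC[C@H](OB(CCCC)CCCC)[C@@H](CO[Si](C)(C)C(C)(C)C)C(=O)N1[C@H](Cc2ccccc2)COC1=O | intermediate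
19 | methyl (2E,4Z,7R,12S,13R)-14-[(4R)-4-benzyl-2-oxo-1,3-oxazolidin-3-yl]-13-{[(tert-butyldimethylsilyl)oxy]methyl}-12-hydroxy-3,5,7-trimethyl-14-oxotetradeca-2,4-dienoate | COC(=O)/C=C(\C)/C=C(/C)C[C@H](C)CCCC[C@H](O)[C@@H](CO[Si](C)(C)C(C)(C)C)C(=O)N1[C@H](Cc2ccccc2)COC1=O | intermediate
20 | peroxy acid: C14 peroxycarboxylic acid of 21, C1 methyl ester and silyl ether intact (not isolated) | COC(=O)/C=C(\C)/C=C(/C)C[C@H](C)CCCC[C@H](O)[C@@H](CO[Si](C)(C)C(C)(C)C)C(=O)OO | intermediate
21 | monoacid: (2R,3S,8R,10Z,12E)-2-{[(tert-butyldimethylsilyl)oxy]methyl}-3-hydroxy-14-methoxy-8,10,12-trimethyl-14-oxotetradeca-10,12-dienoic acid (not isolated) | COC(=O)/C=C(\C)/C=C(/C)C[C@H](C)CCCC[C@H](O)[C@@H](CO[Si](C)(C)C(C)(C)C)C(=O)O | intermediate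
22 | silyl ether diacid: (2E,4Z,7R,12S,13R)-13-{[(tert-butyldimethylsilyl)oxy]methyl}-12-hydroxy-3,5,7-trimethyltetradeca-2,4-dienedioic acid (not isolated) | OC(=O)/C=C(\C)/C=C(/C)C[C@H](C)CCCC[C@H](O)[C@@H](CO[Si](C)(C)C(C)(C)C)C(=O)O | intermediate
23 | (2E,4Z,7R,12S,13R)-12-hydroxy-13-(hydroxymethyl)-3,5,7-trimethyltetradeca-2,4-dienedioic acid | OC(=O)/C=C(\C)/C=C(/C)C[C@H](C)CCCC[C@H](O)[C@@H](CO)C(=O)O | intermediate
24 | (2E,4S,5R,7R,12S,13R)-4,5-epoxy-12-hydroxy-13-(hydroxymethyl)-3,5,7-trimethyltetradec-2-enedioic acid (CNP0468463.3) | C/C(=C\C(=O)O)[C@@H]1O[C@]1(C)C[C@H](C)CCCC[C@H](O)[C@@H](CO)C(=O)O | target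

## Step count and risks

Total steps: 7 (steps 1, 2, 3, 5, 6, 7 in the main line; step 4 makes the aldol partner).
Longest linear sequence: 6 steps (1 → 2 → 3 → 5 → 6 → 7).

**Step 3 (tandem carbocupration, ynoate addition, acetal hydrolysis).** The alkenylcopper 9 may add sluggishly to the β-substituted ynoate, and the cuprio dienoate 10 can equilibrate above about −60 °C and erode the 2E geometry. Fallback: set out from 5, form 9 as before, but quench it with I2 (THF, −45 → 0 °C) to give (1Z,4R)-1-iodo-9,9-dimethoxy-2,4-dimethylnon-1-ene F1. In parallel, syn-stannylcupration of 7 (Bu3SnLi, CuBr·SMe2, THF, −78 °C, then MeOH) gives methyl (2E)-3-(tributylstannyl)but-2-enoate F2. Stille coupling of F1 with F2 (Pd2(dba)3, AsPh3, catalytic CuI, NMP, 40 °C) forms the C3–C4 bond with retention at both partners and comes back to the route at 11, which 1 M HCl/THF converts into 12.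

**Step 7 (epoxidation of the unprotected diacid).** The dianionic substrate may partition poorly, over-oxidise at C2=C3, give insufficient face selectivity, or the epoxy acid may suffer on acidic isolation. Fallback: set out from the neutral aldol adduct 19 and run the same L-series Shi epoxidation there. This gives methyl (2E,4S,5R,7R,12S,13R)-14-[(4R)-4-benzyl-2-oxo-1,3-oxazolidin-3-yl]-13-{[(tert-butyldimethylsilyl)oxy]methyl}-4,5-epoxy-12-hydroxy-3,5,7-trimethyl-14-oxotetradec-2-enoate F3. LiOH/H2O2 (0 °C) converts it into the C14 peroxy acid of the epoxy C1 methyl ester F4, and Na2SO3 reduces this to the epoxy C14 monoacid C1 methyl ester F5. LiOH (THF/MeOH/H2O, 0 → 23 °C) then gives (2E,4S,5R,7R,12S,13R)-13-{[(tert-butyldimethylsilyl)oxy]methyl}-4,5-epoxy-12-hydroxy-3,5,7-trimethyltetradec-2-enedioic acid F6. Fluoride (Bu4NF buffered with AcOH, THF, 0 °C) replaces the acid desilylation and comes back to the route at 24.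

**Step 2 (chemoselective coupling at the triflate).** The functionalised Grignard reagent 4 may attack or exchange at the bromide, or the bromo triflate may decompose in THF before it couples. Fallback: set out from 2 and alkylate lithiated 4,4-dimethoxybut-1-yne (n-BuLi, THF/DMPU, −78 °C; the alkyne is one step from propargyl bromide, Al and HC(OMe)3). This SN2 reaction touches only the triflate and gives (6R)-7-bromo-1,1-dimethoxy-6-methylhept-3-yne F7. Hydrogenation of the alkyne (H2, PtO2, EtOAc, 23 °C) comes back to the route at 5.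

## Further compounds

F1 | step 3 | (1Z,4R)-1-iodo-9,9-dimethoxy-2,4-dimethylnon-1-ene | I/C=C(/C)C[C@H](C)CCCCC(OC)OC
F2 | step 3 | methyl (2E)-3-(tributylstannyl)but-2-enoate | COC(=O)/C=C(\C)[Sn](CCCC)(CCCC)CCCC
F3 | step 7 | methyl (2E,4S,5R,7R,12S,13R)-14-[(4R)-4-benzyl-2-oxo-1,3-oxazolidin-3-yl]-13-{[(tert-butyldimethylsilyl)oxy]methyl}-4,5-epoxy-12-hydroxy-3,5,7-trimethyl-14-oxotetradec-2-enoate | COC(=O)/C=C(\C)[C@@H]1O[C@]1(C)C[C@H](C)CCCC[C@H](O)[C@@H](CO[Si](C)(C)C(C)(C)C)C(=O)N1[C@H](Cc2ccccc2)COC1=O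
F4 | step 7 | C14 peroxy acid of the epoxy C1 methyl ester (silyl ether intact) | COC(=O)/C=C(\C)[C@@H]1O[C@]1(C)C[C@H](C)CCCC[C@H](O)[C@@H](CO[Si](C)(C)C(C)(C)C)C(=O)OO
F5 | step 7 | epoxy C14 monoacid C1 methyl ester (silyl ether intact) | COC(=O)/C=C(\C)[C@@H]1O[C@]1(C)C[C@H](C)CCCC[C@H](O)[C@@H](CO[Si](C)(C)C(C)(C)C)C(=O)O
F6 | step 7 | (2E,4S,5R,7R,12S,13R)-13-{[(tert-butyldimethylsilyl)oxy]methyl}-4,5-epoxy-12-hydroxy-3,5,7-trimethyltetradec-2-enedioic acid | OC(=O)/C=C(\C)[C@@H]1O[C@]1(C)C[C@H](C)CCCC[C@H](O)[C@@H](CO[Si](C)(C)C(C)(C)C)C(=O)O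
F7 | step 2 | (6R)-7-bromo-1,1-dimethoxy-6-methylhept-3-yne | BrC[C@H](C)CC#CCC(OC)OC
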